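**Retrosynthetic overview**

1. Target 18 ⇐ E-enal 17 (aldehyde oxidation) ⇐ tertiary vinyl carbinol 14 by an oxidative [3,3]-sigmatropic chromate shift that makes the C15–O bond and the 13E olefin (key step).
2. 14 ⇐ methyl ketone 12 (vinyl Grignard, then 18-O-acetylation) ⇐ δ-lactone 11 (CH3Li) ⇐ isopropyl ketone 9 (Baeyer–Villiger excision of the isopropyl group).
3. 9 ⇐ exocyclic olefin 8 (radical Markovnikov hydration sets C8) ⇐ keto-enal 4 by reductive transposition through an allylic diazene ([1,5]-sigmatropic hydrogen shift).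
4. 4 ⇐ abietinol 2 (ozonolysis of C13=C14 opens ring C) ⇐ (−)-abietic acid 1 (LiAlH4).
5. Rings: no carbocycle is built. Rings A and B, with C4, C5, C9 and C10, come intact from 1; ring C is cut open; the only ring closed on the way is the temporary δ-lactone of 11.

Assumption: the target is read as (13E)-18-acetoxy-8α-hydroxylabd-13-en-15-oic acid of the normal labdane series (CH2OAc = C18, 4α, trans to the C10 methyl), and recrystallised commercial (−)-abietic acid is the chiral starting material.

Numbering: abietane numbering is used for 1–9 and labdane numbering from 10 on (abietane C14 becomes labdane C17). The selectivities quoted below are estimates from analogous substrates, not measured values.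

**Route**

Step 1
Reactants: 1 (−)-abietic acid
Product: 2 abietinol (abieta-7,13-dien-18-ol)
Conditions: LiAlH4, THF, 0 °C → reflux; then H2O, aq. NaOH
Reagents that add atoms: none
Why: LiAlH4 reduction of the carboxylic acid gives the neopentyl primary alcohol and leaves the unactivated diene and the four bought stereocentres (C4, C5, C9, C10) untouched.

Step 2
Reactants: 2 abietinol
Product: 4 18-hydroxy-13-oxo-13,14-secoabiet-7-en-14-al, via secondary 13,14-ozonide 3 (not isolated)
Conditions: O3 (1.0 equiv), CH2Cl2, −78 °C; then Me2S, −78 °C → rt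
Reagents that add atoms: ozone, [O-][O+]=O
Why: In this regioselective ozonolysis with reductive work-up, one equivalent of ozone should cleave the more exposed C13=C14 bond of the diene first, and the remaining C7=C8 bond is then part of an electron-poor enal and resists further attack, so ring C opens without touching C9.

Step 3
Reactants: 4 18-hydroxy-13-oxo-13,14-secoabiet-7-en-14-al
Product: 8 18-hydroxy-13,14-secoabiet-8(14)-en-13-one, via C14 tosylhydrazone 5 (not isolated), via N-boryl tosylhydrazine 6 (not isolated), via allylic diazene 7 (not isolated)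
Conditions: TsNHNH2 (1.05 equiv), THF, rt; then catecholborane (3 equiv), CHCl3, 0 °C; then NaOAc·3H2O, 60 °C
Reagents that add atoms: none
Why: In this Kabalka-type reductive 1,3-transposition the aldehyde condenses much faster than the hindered isopropyl ketone, hydride adds 1,2 to C=N, and the allylic diazene loses N2 in a [1,5]-sigmatropic hydrogen shift (retro-ene) that puts H on C7 and the double bond exocyclic at C8=C14, with no stereocentre formed.

Step 4
Reactants: 8 18-hydroxy-13,14-secoabiet-8(14)-en-13-one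
Product: 9 8α,18-dihydroxy-13,14-secoabietan-13-one (8β-CH3)
Conditions: Mn(dpm)3 (10 mol %; dpm = 2,2,6,6-tetramethylheptane-3,5-dionate), PhSiH3 (2.5 equiv), O2 (1 atm), iPrOH/CH2Cl2, 0 °C → rt
Reagents that add atoms: dioxygen, O=O
Why: In this Mukaiyama hydration (hydrogen-atom transfer, Markovnikov) H adds to the CH2 terminus and O2 traps the tertiary C8 radical from the α face, away from the axial C10 methyl, giving the equatorial 8α-OH and axial 8β-CH3 as in sclareol (substrate control, d.r. expected about 4:1, minor epimer removed by chromatography).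

Step 5
Reactants: 9 8α,18-dihydroxy-13,14-secoabietan-13-one
Product: 11 18-hydroxyambreinolide (8α,18-dihydroxy-14,15,16-trinorlabdan-13-oic acid 13→8 lactone), via isopropyl ester 10 (not isolated)
Conditions: mCPBA (3 equiv), Na2HPO4, CH2Cl2, rt, 48 h; aqueous wash; crude 10, TsOH·H2O (5 mol %), PhMe, 50 °C
Reagents that add atoms: mCPBA, OOC(=O)c1cccc(Cl)c1
Why: Baeyer–Villiger oxidation with preferred migration of the secondary isopropyl group turns the ketone into the isopropyl ester, which the 8α-OH closes to the six-membered lactone by acid-catalysed acyl substitution that does not touch C8.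

Step 6
Reactants: 11 18-hydroxyambreinolide
Product: 12 8α,18-dihydroxy-14,15-dinorlabdan-13-one
Conditions: CH3Li (2.2 equiv), THF, −78 °C; aq. NH4Cl, −78 °C
Reagents that add atoms: methyllithium, [Li]C
Why: In this mono-addition of an organolithium to a lactone, the first equivalent deprotonates the 18-OH and the tetrahedral lithium hemiketal alkoxide persists at −78 °C, collapsing to the methyl ketone only on quench, so over-addition is avoided.

Step 7
Reactants: 12 8α,18-dihydroxy-14,15-dinorlabdan-13-one
Product: 13 labd-14-ene-8α,13,18-triol (18-hydroxysclareol, 13-epimer mixture)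
Conditions: CH2=CHMgBr (4 equiv), THF, 0 °C → rt; aq. NH4Cl
Reagents that add atoms: vinylmagnesium bromide, C=C[Mg]Br
Why: Grignard 1,2-addition to the methyl ketone (after deprotonation of both hydroxyls) installs C14 and C15, and the new C13 centre forms as an uncontrolled mixture of about 1:1, which does not matter because C13 becomes sp2 in step 9.

Step 8
Reactants: 13 labd-14-ene-8α,13,18-triol
Product: 14 18-acetoxylabd-14-ene-8α,13-diol (13-epimer mixture)
Conditions: Ac2O (1.2 equiv), pyridine, 0 °C → rt
Reagents that add atoms: acetic anhydride, CC(=O)OC(C)=O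
Why: This chemoselective O-acylation acetylates only the primary 18-OH, since the two tertiary alcohols do not react with Ac2O/pyridine without a stronger acyl-transfer catalyst.

Step 9
Reactants: 14 18-acetoxylabd-14-ene-8α,13-diol
Product: 17 (13E)-18-acetoxy-8α-hydroxylabd-13-en-15-al, via tertiary chlorochromate ester 15 (not isolated), via primary allylic chlorochromate ester 16 (not isolated)
Conditions: [C5H5NH][CrO3Cl] (3 equiv), 4 Å molecular sieves, CH2Cl2, rt; SiO2 chromatography (E from Z)
Reagents that add atoms: pyridinium chlorochromate [C5H5NH][CrO3Cl], c1cc[nH+]cc1.[O-][Cr](=O)(=O)Cl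
Why: In this Babler–Dauben oxidative transposition the tertiary allylic chromate ester undergoes a [3,3]-sigmatropic shift that forms the C15–O bond and the C13=C14 double bond, and the primary chromate is then oxidised to the enal, with both C13 epimers converging, the E isomer favoured by about 3:1 through the chair with the large chain equatorial, and the non-allylic tertiary 8-OH unable to be oxidised.

Step 10
Reactants: 17 (13E)-18-acetoxy-8α-hydroxylabd-13-en-15-al
Product: 18 (13E)-18-acetoxy-8α-hydroxylabd-13-en-15-oic acid (target)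
Conditions: NaClO2, NaH2PO4, 2-methyl-2-butene, t-BuOH/H2O, 0 °C → rt
Reagents that add atoms: NaClO2, [Na+].[O-]Cl=O
Why: Pinnick oxidation converts the enal to the acid under buffered conditions that leave the acetate, the tertiary alcohol and the olefin geometry unchanged.

**Compound list**

1 | (−)-abietic acid, abieta-7,13-dien-18-oic acid (4α-CO2H, 4β-CH3, 5α-H, 9α-H, 10β-CH3; 4R,5R,9R,10R) | OC(=O)[C@]1(C)CCC[C@]2(C)[C@@H](CCC(C(C)C)=C3)C3=CC[C@@H]12 | starting material
2 | abietinol, abieta-7,13-dien-18-ol (centres as in 1) | OC[C@]1(C)CCC[C@]2(C)[C@@H](CCC(C(C)C)=C3)C3=CC[C@@H]12 | intermediate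
3 | secondary 13,14-ozonide of 2 (1,2,4-trioxolane across C13 and C14, mixture at these two carbons) | OC[C@]1(C)CCC[C@]2(C)[C@@H](CCC3(C(C)C)OOC4O3)C4=CC[C@@H]12 | intermediate (not isolated)
4 | 18-hydroxy-13-oxo-13,14-secoabiet-7-en-14-al (CHO on C8 of the C7=C8 bond; C9 α-H carries the β-CH2CH2COCH(CH3)2 chain) | OC[C@]1(C)CCC[C@]2(C)[C@@H](CCC(=O)C(C)C)C(C=O)=CC[C@@H]12 | intermediate
5 | C14 tosylhydrazone of 4 | OC[C@]1(C)CCC[C@]2(C)[C@@H](CCC(=O)C(C)C)C(C=NNS(=O)(=O)c3ccc(C)cc3)=CC[C@@H]12 | intermediate (not isolated)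
6 | N-(1,3,2-benzodioxaborol-2-yl) tosylhydrazine from 1,2-hydride addition to 5 | OC[C@]1(C)CCC[C@]2(C)[C@@H](CCC(=O)C(C)C)C(CN(B3Oc4ccccc4O3)NS(=O)(=O)c3ccc(C)cc3)=CC[C@@H]12 | intermediate (not isolated)
7 | allylic diazene (C7=C8–C14H2–N=NH) | OC[C@]1(C)CCC[C@]2(C)[C@@H](CCC(=O)C(C)C)C(CN=N)=CC[C@@H]12 | intermediate (not isolated)
8 | 18-hydroxy-13,14-secoabiet-8(14)-en-13-one (exocyclic C8=CH2) | OC[C@]1(C)CCC[C@]2(C)[C@@H](CCC(=O)C(C)C)C(=C)CC[C@@H]12 | intermediate
9 | 8α,18-dihydroxy-13,14-secoabietan-13-one (8α-OH equatorial, 8β-CH3 axial) | OC[C@]1(C)CCC[C@]2(C)[C@@H](CCC(=O)C(C)C)[C@](C)(O)CC[C@@H]12 | intermediate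
10 | isopropyl 8α,18-dihydroxy-14,15,16-trinorlabdan-13-oate | OC[C@]1(C)CCC[C@]2(C)[C@@H](CCC(=O)OC(C)C)[C@](C)(O)CC[C@@H]12 | intermediate (not isolated)
11 | 18-hydroxyambreinolide (δ-lactone between C13 and the 8α-oxygen, 8β-CH3, 9α-H) | OC[C@]1(C)CCC[C@]2(C)[C@H]3CCC(=O)O[C@]3(C)CC[C@@H]12 | intermediate
12 | 8α,18-dihydroxy-14,15-dinorlabdan-13-one (in equilibrium with its cyclic hemiketal) | OC[C@]1(C)CCC[C@]2(C)[C@@H](CCC(C)=O)[C@](C)(O)CC[C@@H]12 | intermediate
13 | labd-14-ene-8α,13,18-triol (C13 epimer mixture) | OC[C@]1(C)CCC[C@]2(C)[C@@H](CCC(C)(O)C=C)[C@](C)(O)CC[C@@H]12 | intermediate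
14 | 18-acetoxylabd-14-ene-8α,13-diol (C13 epimer mixture) | CC(=O)OC[C@]1(C)CCC[C@]2(C)[C@@H](CCC(C)(O)C=C)[C@](C)(O)CC[C@@H]12 | intermediate
15 | C13 chlorochromate ester of 14 | CC(=O)OC[C@]1(C)CCC[C@]2(C)[C@@H](CCC(C)(O[Cr](=O)(=O)Cl)C=C)[C@](C)(O)CC[C@@H]12 | intermediate (not isolated)
16 | (13E)-C15 chlorochromate ester after the [3,3] shift | CC(=O)OC[C@]1(C)CCC[C@]2(C)[C@@H](CC/C(C)=C/CO[Cr](=O)(=O)Cl)[C@](C)(O)CC[C@@H]12 | intermediate (not isolated)
17 | (13E)-18-acetoxy-8α-hydroxylabd-13-en-15-al | CC(=O)OC[C@]1(C)CCC[C@]2(C)[C@@H](CC/C(C)=C/C=O)[C@](C)(O)CC[C@@H]12 | intermediate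
18 | (13E)-18-acetoxy-8α-hydroxylabd-13-en-15-oic acid (4α-CH2OAc, 4β-CH3, 5α-H, 8α-OH, 8β-CH3, 9α-H, 10β-CH3) | CC(=O)OC[C@]1(C)CCC[C@]2(C)[C@@H](CC/C(C)=C/C(=O)O)[C@](C)(O)CC[C@@H]12 | target

**Step count and risks**

Total steps: 10. Longest linear sequence: 10 steps from 1 (fully linear).

Stereochemistry: C4, C5, C9 and C10 are bought in 1 and never touched; C8 is set in step 4 by substrate control; the 13E geometry is set in step 9.

Three steps most likely to fail:

Step 3 is risky because hydrazone formation and borane reduction must discriminate the enal from a free ketone in one pot. The fallback sets out from 4. NaBH(OAc)3 (benzene/AcOH, rt) reduces only the aldehyde to the allylic alcohol 14,18-dihydroxy-13,14-secoabiet-7-en-13-one F1. A Mitsunobu reaction with 2-nitrobenzenesulfonylhydrazide (PPh3, DEAD, THF, −30 °C; the neopentyl 18-OH does not react) gives the N-allyl-N-(2-nitrobenzenesulfonyl)hydrazine F2. On warming to rt this loses the sulfinic acid to give the diazene, so the fallback comes back to the route at 7 and hence 8.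

Step 4 is risky because the facial selectivity of radical trapping at C8 may be modest. The fallback sets out from 8. Excess mCPBA (Na2HPO4, CH2Cl2) epoxidises the exocyclic olefin from the α face and carries out the Baeyer–Villiger oxidation in the same pot, giving the epoxy ester isopropyl 8α,17-epoxy-18-hydroxy-14,15,16-trinorlabdan-13-oate F3. PhSeNa (from (PhSe)2 and NaBH4, EtOH) opens the epoxide at its CH2 terminus to the hydroxy selenide isopropyl 8α,18-dihydroxy-17-(phenylselanyl)-14,15,16-trinorlabdan-13-oate F4. Bu3SnH/AIBN (PhMe, 80 °C) removes selenium and the fallback comes back to the route at 10, which is closed to 11 as in step 5.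

Step 9 is risky for two reasons: the free 8α-OH can capture an ionised allylic chromate to give 8,13-cyclic ethers, and the E/Z ratio is only moderate (the Z-enal can be re-equilibrated with catalytic iodine and recycled). The fallback sets out from 12. Horner–Wadsworth–Emmons olefination with allyl diethylphosphonoacetate and NaH (THF, 0 → 50 °C) gives the allyl ester allyl (13E)-8α,18-dihydroxylabd-13-en-15-oate F5 (E/Z about 5:1, separable). Ac2O/pyridine gives its 18-acetate allyl (13E)-18-acetoxy-8α-hydroxylabd-13-en-15-oate F6. Pd(PPh3)4 and morpholine (THF, rt) remove the allyl group without touching the acetate, and the fallback comes back to the route at 18.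

**Further compounds**

F1 | step 3 | 14,18-dihydroxy-13,14-secoabiet-7-en-13-one | OC[C@]1(C)CCC[C@]2(C)[C@@H](CCC(=O)C(C)C)C(CO)=CC[C@@H]12
F2 | step 3 | N-allyl-N-(2-nitrobenzenesulfonyl)hydrazine derived from F1 | OC[C@]1(C)CCC[C@]2(C)[C@@H](CCC(=O)C(C)C)C(CN(N)S(=O)(=O)c3ccccc3[N+](=O)[O-])=CC[C@@H]12
F3 | step 4 | isopropyl 8α,17-epoxy-18-hydroxy-14,15,16-trinorlabdan-13-oate | OC[C@]1(C)CCC[C@]2(C)[C@@H](CCC(=O)OC(C)C)[C@]3(OC3)CC[C@@H]12
F4 | step 4 | isopropyl 8α,18-dihydroxy-17-(phenylselanyl)-14,15,16-trinorlabdan-13-oate | OC[C@]1(C)CCC[C@]2(C)[C@@H](CCC(=O)OC(C)C)[C@](C[Se]c3ccccc3)(O)CC[C@@H]12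
F5 | step 9 | allyl (13E)-8α,18-dihydroxylabd-13-en-15-oate | OC[C@]1(C)CCC[C@]2(C)[C@@H](CC/C(C)=C/C(=O)OCC=C)[C@](C)(O)CC[C@@H]12
F6 | step 9 | allyl (13E)-18-acetoxy-8α-hydroxylabd-13-en-15-oate | CC(=O)OC[C@]1(C)CCC[C@]2(C)[C@@H](CC/C(C)=C/C(=O)OCC=C)[C@](C)(O)CC[C@@H]12
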